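All runs were generated by integration on assumed constants; the scatter is artificial.

- At 2.0 h no run had been read; the earliest reading, noon at 0.625 d, came later, so that answer had to be bracketed.

the same everywhere: starting material 10 mM

| flask | reagent | free catalyst | remark | time |
|---|---|---|---|---|
| noon | 10 mM | 0.35 mM | run made earlier |  |
| winter | 10 mM | 0.55 mM | run made earlier |  |
| midnight | 5 mM | 0.25 mM | run made earlier |  |
| flask | 10.0 mM | 0.25 mM |  | 6.0 d |

| run | time / d | target / % | isomer of the product / % |
|---|---|---|---|
| noon | 0.625 | 11.0 | 7.1 |
| noon | 1.25 | 10.4 | 7.7 |
| noon | 3.00 | 10.6 | 8.7 |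
| noon | 8.00 | 11.5 | 8.8 |
| winter | 1.67 | 15.9 | 12.4 |
| winter | 4.00 | 16.3 | 12.5 |
| winter | 5.00 | 16.3 | 12.3 |
| winter | 8.00 | 17.5 | 11.5 |
| midnight | 0.833 | 3.4 | 2.7 |
| midnight | 2.50 | 5.4 | 2.6 |
| midnight | 5.00 | 4.7 | 2.6 |
| midnight | 8.00 | 4.6 | 3.2 |

(standard deviation of a reading: 0.5 percentage points)

* share of target in target plus isomer of the product at 2.0 h
* share of target in target plus isomer of the product at 6.0 d
* which of target and isomer of the product there is more of at 6.0 d



- Pooled, the noon and winter readings gave 57.5%; I called this s∞, the plateau share, target over target plus isomer of the product once the two stop moving, the mark of thermodynamic control.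
- My lower bound at 2.0 h was s∞, the case of both products born side by side in that ratio.
- My upper bound assumed that isomer of the product arises from target, with the share falling from 100% towards s∞. The first noon reading, 60.8%, taken at face value despite its scatter, gave a half-life of the share's distance from s∞ near 4.06 h; carried over to this flask, that put an estimated top at 87.7%.
- I committed to the middle, 72.6%, and to s∞ at 6.0 d, which is much longer than that half-life.
- The forecast gave 58% and 58%, with target ahead, placing the early share on my lower bound: "I assume the same selectivity but give it a wider range".
- The flask gave 76.0% at 2.0 h, inside the bracket, and 57.1% at 6.0 d, with target ahead.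

    target ⇌ isomer of the product (K = 0.750, k = 0.510 /h)
    reagent + free catalyst + intermediate → free catalyst + target (k = 51000 /M²/h)
    starting material + free catalyst ⇌ free catalyst + intermediate (K = 0.260, k = 1100 /M/h)
    free catalyst → spent catalyst (k = 0.130 /h)

- In this flask at 6.0 d, s∞ times the 14.6% of product gives 8.41% target, and the flask held 8.37%. A neighbouring flask, the same but with 1.0 mM free catalyst, showed 73.1% at 2.0 h, again below the top, and 57.1% at 6.0 d. Its 42.8% of product times s∞ gives 24.6%, and it held 24.4% target.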